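The numbers in the tables were computed with constants of no real substance, and the scatter is random.

If you want to know what a late flask holds, first count how many times a change you can read has turned over by then.

| setting | alpha | eta | flask |
|---|---|---|---|
| substrate | 0.20 M | 0.30 M | 0.20 M |
| gas | 30 mM (held) | 30 mM (held) | 30 mM (held) |
| temperature | −20 °C | −35 °C | −20 °C |
| remark | the very flask that is asked about, followed so far | run made earlier |  |
| time |  |  | 40 h |

- alpha (time / h: target / %, substrate / %): 2.00: 17, 35; 6.00: 14, 0; 12.0: 14, 0; 15.0: 14, 0; 25.0: 15, 0
- eta (time / h: target / %, substrate / %): 2.00: 8, 75; 5.00: 16, 47; 6.00: 17, 45; 10.0: 19, 23; 12.0: 22, 18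

(each reading ± 1.5 percentage points)

- ash: at 40 h take out 90 % of the target then present, then wait 3.0 d
- elm: at 40 h add substrate, 50.0 % of the amount charged, then wait 3.0 d
- alder: at 40 h raise the temperature by 20 K, then wait 3.0 d
- cedar: change nothing and wait 3.0 d more

- what is taken out of target is counted as made
- at the start none of the gas is in solution
- additions bring no volume worth counting

- target, in percent of the substrate first charged, at 40 h
- the remedy with the largest gain of target, or "none" below 2 percentage points (ash / elm / alder / cedar / none)
- target present, with what was taken out counted in, in percent of the substrate first charged, after alder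
- target present, with what was taken out counted in, in percent of the substrate first charged, after cedar

How long does the substrate last in the alpha run, which is this very flask? At 2.00 h it reads 35 %. With the gas held, I treat its loss as pseudo-first-order, which gives a half-life, as a reading, of 1.32 h.

How often does that fit into 40 h? It fits 30.3 times. This number of half-lives within the time is what I carry on, the turnover count.

What does the count tell you? That count leaves hardly any substrate, so I expect no further feed to target by 40 h and nothing gained from cedar.

And target at 40 h? The last 4 target readings of the alpha run average 14.3 %, and that is my number.

Then why 17 % at 2.00 h? That reading stands 3 percentage points above the next, twice the scatter. It is a weak sign that target may pass into something unseen and then stop.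

So what does warming do? My count of substrate does not say, so I name no remedy.

The forecast gives 14.5 % at 40 h where my average stands at 14.3 %, 14.5 % after cedar and 13.5 % after alder, and where I name no remedy it picks elm, saying “Warming has no evidence of benefit”.

The flask gives 14.4 % at 40 h and 14.4 % after cedar. The best remedy is alder, with 26.2 % and a gain of 12 points, more than 8.3 points for ash or 7.1 points for elm.

    substrate + coupling partner → target (k = 0.130 M⁻¹ min⁻¹, Ea = 51.0 kJ mol⁻¹)
    substrate + 2 coupling partner → side product (k = 6.80 M⁻² min⁻¹, Ea = 47.0 kJ mol⁻¹)
    target ⇌ isomer of the product (K = 1.80, k = 0.00960 min⁻¹, Ea = 81.0 kJ mol⁻¹, ΔH = −35.0 kJ mol⁻¹)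
    gas ⇌ coupling partner, rate k4*(csat - [coupling partner]) (kL = 1.00 min⁻¹)
    (constants at −20 °C)

The same count applies to target: the forward step into isomer of the product, the way back not counted, has a half-life of 1.2 h, short against 40 h, which makes 33.3 forward half-lives beside the 30.3 read for the substrate, and this flask holds target 14.4 % and isomer of the product 25.8 % at 40.0 h, as it still does at 400 h. The flask kept at −45 °C has 14.7 % of its substrate left at 40.0 h, a count of 2.77 against 30.3 here, and it holds isomer of the product 5.62 % beside target 23.6 %.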